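**Retrosynthetic overview**

1. The target is (2S)-pinocembrin joined through C6 to an 8-aryl goniotriol-type lactone. Ring C (O1, C2, C3, C4, C4a, C8a) is closed last by a biomimetic, catalyst-controlled 6-endo-trig oxa-Michael addition of the C8a hydroxyl onto an (E)-chalcone (O1–C2 bond), the laboratory counterpart of the chalcone isomerase step.
2. Enabling feature: the β-aryloxy ketone O1–C2–C3–C4(=O) of ring C, together with the local twofold axis of ring A through C6 and C8a. O1 is the only oxygen para to the side chain while O5 and O7 flank it, so O5/O7 travel as a pair of MOM ethers and O1 alone as a silyl ether; C4a and C8 are equivalent for acylation, and closure can only give the 6-substituted flavanone.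
3. Chalcone: aryllithium (from Br at the future C4a) plus cinnamic Weinreb amide. Lactone: ring-closing metathesis of an L6 acrylate onto the L5 vinyl carbinol. L5–L6 bond: chelation-controlled γ-silyloxyallylation of an α-MOM-oxy aldehyde.
4. L8–aryl bond and the L7/L8 stereocentres: copper-catalysed SN2 opening (inversion) of the TES ether of (2S,3S)-3-phenylglycidol at the benzylic carbon by the 2,6-bis(MOM-oxy)aryl Grignard reagent.
5. Ring order: ring A and both phenyl rings are bought, the dihydropyranone ring is formed in step 12, ring C in step 14.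

Key step: step 14

Numbering: flavanone atoms carry the usual locants; L2–L6 are the lactone ring atoms (L2 = C=O, L5 = CH–O, L6 = ring CH–O), L7 is the carbinol carbon and L8 the diarylmethine carbon of the side chain.

Assumption: the quinidine-derived thiourea is taken to deliver the phenoxide to the enone face that gives (2S); if the opposite face is preferred, its quinine-derived (8S,9S) pseudoenantiomer is used in its place.

**Route**

Step 1
Reactants: 1 phloroglucinol
Product: 2 5-(triisopropylsilyloxy)benzene-1,3-diol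
Conditions: TIPSCl (1.0 equiv), imidazole, DMF, 0 °C to rt
Reagents that add atoms: chlorotriisopropylsilane (TIPSCl), CC(C)[Si](Cl)(C(C)C)C(C)C
Why: Statistical monosilylation of the threefold-symmetric triol (silyl ether formation), in which the bulky TIPS group slows a second silylation and unreacted triol and bis-silyl ether can be separated and recycled.

Step 2
Reactants: 2 5-(triisopropylsilyloxy)benzene-1,3-diol
Product: 3 [3,5-bis(methoxymethoxy)phenoxy]triisopropylsilane
Conditions: MOMCl (2.5 equiv), i-Pr2NEt, CH2Cl2, 0 °C to rt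
Reagents that add atoms: chloromethyl methyl ether (MOMCl), COCCl
Why: O-alkylation of both remaining phenols with the α-chloro ether under amine base (MOM acetal formation) gives the C2v-symmetric arene in which the unique oxygen (future O1) is already differentiated from the pair (future O5/O7).

Step 3
Reactants: 4 (2S,3S)-3-phenylglycidol
Product: 5 triethyl{[(2S,3S)-3-phenyloxiran-2-yl]methoxy}silane
Conditions: TESCl, imidazole, CH2Cl2, 0 °C
Reagents that add atoms: chlorotriethylsilane (TESCl), CC[Si](Cl)(CC)CC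
Why: Silylation of the primary alcohol (silyl ether formation) removes the acidic proton before the organometallic step and leaves both epoxide stereocentres untouched.

Step 4
Reactants: 3 [3,5-bis(methoxymethoxy)phenoxy]triisopropylsilane; 5 triethyl{[(2S,3S)-3-phenyloxiran-2-yl]methoxy}silane
Product: 8 (2R,3S)-3-[2,6-bis(methoxymethoxy)-4-(triisopropylsilyloxy)phenyl]-3-phenyl-1-(triethylsilyloxy)propan-2-ol, via aryllithium 6 (not isolated), via arylmagnesium bromide 7 (not isolated)
Conditions: n-BuLi, THF, 0 °C; MgBr2·OEt2, 0 °C; CuI (10 mol%), then 5, −30 to 0 °C; H2O work-up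
Reagents that add atoms: none
Why: Directed ortho-lithiation occurs between the two MOM-oxy groups (the positions next to the bulky, non-coordinating OTIPS group are shielded), and after transmetalation the copper-catalysed Grignard opening of the trans-epoxide takes place at the benzylic carbon by SN2 with inversion, which sets L8 (S) while L7 keeps the glycidol configuration.

Step 5
Reactants: 8 (2R,3S)-3-[2,6-bis(methoxymethoxy)-4-(triisopropylsilyloxy)phenyl]-3-phenyl-1-(triethylsilyloxy)propan-2-ol
Product: 9 triethyl{(2R,3S)-3-[2,6-bis(methoxymethoxy)-4-(triisopropylsilyloxy)phenyl]-2-(methoxymethoxy)-3-phenylpropoxy}silane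
Conditions: MOMCl, i-Pr2NEt, CH2Cl2, 0 to 40 °C
Reagents that add atoms: chloromethyl methyl ether (MOMCl), COCCl
Why: MOM acetal formation on the secondary L7 alcohol under non-alkoxide conditions (no silyl migration) installs the chelating α-alkoxy group needed in step 10 and later keeps this hydroxyl away from the unsaturated lactone.

Step 6
Reactants: 9 triethyl{(2R,3S)-3-[2,6-bis(methoxymethoxy)-4-(triisopropylsilyloxy)phenyl]-2-(methoxymethoxy)-3-phenylpropoxy}silane
Product: 10 {(2R,3S)-3-[3-bromo-2,6-bis(methoxymethoxy)-4-(triisopropylsilyloxy)phenyl]-2-(methoxymethoxy)-3-phenylpropoxy}triethylsilane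
Conditions: NBS (1.0 equiv), CH2Cl2, −40 to 0 °C, dark
Reagents that add atoms: N-bromosuccinimide (NBS), O=C1CCC(=O)N1Br
Why: Electrophilic aromatic bromination of the electron-rich trialkoxyarene, in which the two free ring positions are equivalent through rotation about the aryl–L8 bond, so that a single monobromide with Br on the future C4a (next to OTIPS) should result.

Step 7
Reactants: 10 {(2R,3S)-3-[3-bromo-2,6-bis(methoxymethoxy)-4-(triisopropylsilyloxy)phenyl]-2-(methoxymethoxy)-3-phenylpropoxy}triethylsilane; 11 (E)-N-methoxy-N-methylcinnamamide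
Product: 14 (E)-1-{2,4-bis(methoxymethoxy)-3-[(1S,2R)-2-(methoxymethoxy)-1-phenyl-3-(triethylsilyloxy)propyl]-6-(triisopropylsilyloxy)phenyl}-3-phenylprop-2-en-1-one, via aryllithium 12 (not isolated), via lithium hemiaminal alkoxide 13 (not isolated)
Conditions: t-BuLi (2.1 equiv), THF, −78 °C; 11, −78 to −40 °C; H2O
Reagents that add atoms: none
Why: Bromine–lithium exchange at −78 °C is followed by 1,2-addition of the aryllithium to the Weinreb amide to give a chelated tetrahedral adduct that collapses to the (E)-enone only on work-up (Weinreb ketone synthesis), the low temperature suppressing O-to-C silyl migration.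

Step 8
Reactants: 14 (E)-1-{2,4-bis(methoxymethoxy)-3-[(1S,2R)-2-(methoxymethoxy)-1-phenyl-3-(triethylsilyloxy)propyl]-6-(triisopropylsilyloxy)phenyl}-3-phenylprop-2-en-1-one
Product: 15 (2R,3S)-3-{3-[(E)-cinnamoyl]-2,6-bis(methoxymethoxy)-4-(triisopropylsilyloxy)phenyl}-2-(methoxymethoxy)-3-phenylpropanal
Conditions: (COCl)2, DMSO, CH2Cl2, −78 to −40 °C; Et3N, −78 to 0 °C
Reagents that add atoms: none
Why: Under Swern conditions the primary triethylsilyl ether is cleaved by the chlorosulfonium reagent and oxidised in the same flask to the aldehyde (Swern oxidation with oxidative desilylation), the cold amine treatment keeping the α-alkoxy stereocentre L7 intact.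

Step 9
Reactants: 16 allyloxy(tert-butyl)dimethylsilane
Product: 18 (Z)-tert-butyldimethyl{[3-(tributylstannyl)prop-1-en-1-yl]oxy}silane, via lithiated allyl silyl ether 17 (not isolated)
Conditions: s-BuLi, THF, −78 °C; Bu3SnCl, −78 °C to rt
Reagents that add atoms: tributyltin chloride, CCCC[Sn](Cl)(CCCC)CCCC
Why: α-Lithiation of the allyl silyl ether gives the oxygen-chelated (Z)-oxyallyl anion, which is stannylated at the γ-carbon to the (Z)-γ-silyloxyallylstannane (allyl anion formation and γ-selective trapping).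

Step 10
Reactants: 15 (2R,3S)-3-{3-[(E)-cinnamoyl]-2,6-bis(methoxymethoxy)-4-(triisopropylsilyloxy)phenyl}-2-(methoxymethoxy)-3-phenylpropanal; 18 (Z)-tert-butyldimethyl{[3-(tributylstannyl)prop-1-en-1-yl]oxy}silane
Product: 19 (E)-1-{3-[(1S,2R,3S,4S)-4-(tert-butyldimethylsilyloxy)-3-hydroxy-2-(methoxymethoxy)-1-phenylhex-5-en-1-yl]-2,4-bis(methoxymethoxy)-6-(triisopropylsilyloxy)phenyl}-3-phenylprop-2-en-1-one
Conditions: MgBr2·OEt2 (3 equiv), CH2Cl2, −25 °C; H2O work-up
Reagents that add atoms: none
Why: MgBr2 chelates the aldehyde oxygen and the α-MOM-oxy group (Cram-chelate model) and the (Z)-γ-silyloxyallylstannane attacks the face away from the diarylmethyl group through an open SE2' transition state, so that L6 is formed syn to L7 and L5 syn to L6 (chelation-controlled γ-alkoxyallylstannane addition).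

Step 11
Reactants: 19 (E)-1-{3-[(1S,2R,3S,4S)-4-(tert-butyldimethylsilyloxy)-3-hydroxy-2-(methoxymethoxy)-1-phenylhex-5-en-1-yl]-2,4-bis(methoxymethoxy)-6-(triisopropylsilyloxy)phenyl}-3-phenylprop-2-en-1-one; 20 acryloyl chloride
Product: 21 (1S,2R,3S,4S)-4-(tert-butyldimethylsilyloxy)-1-{3-[(E)-cinnamoyl]-2,6-bis(methoxymethoxy)-4-(triisopropylsilyloxy)phenyl}-2-(methoxymethoxy)-1-phenylhex-5-en-3-yl acrylate
Conditions: i-Pr2NEt, CH2Cl2, −20 to 0 °C
Reagents that add atoms: none
Why: Acylation of the only free hydroxyl (L6) with the acid chloride under amine base (esterification) places the acrylate on the oxygen that becomes the lactone ring oxygen, without touching a stereocentre.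

Step 12
Reactants: 21 (1S,2R,3S,4S)-4-(tert-butyldimethylsilyloxy)-1-{3-[(E)-cinnamoyl]-2,6-bis(methoxymethoxy)-4-(triisopropylsilyloxy)phenyl}-2-(methoxymethoxy)-1-phenylhex-5-en-3-yl acrylate
Product: 22 (5S,6S)-5-(tert-butyldimethylsilyloxy)-6-[(1R,2S)-2-{3-[(E)-cinnamoyl]-2,6-bis(methoxymethoxy)-4-(triisopropylsilyloxy)phenyl}-1-(methoxymethoxy)-2-phenylethyl]-5,6-dihydro-2H-pyran-2-one
Conditions: second-generation Grubbs catalyst (7 mol%), CH2Cl2 (2 mM), 40 °C
Reagents that add atoms: none
Why: Ring-closing metathesis between the acrylate and the vinyl group closes the six-membered α,β-unsaturated lactone with loss of ethene, the conjugated 1,2-disubstituted chalcone alkene being inert to the catalyst.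

Step 13
Reactants: 22 (5S,6S)-5-(tert-butyldimethylsilyloxy)-6-[(1R,2S)-2-{3-[(E)-cinnamoyl]-2,6-bis(methoxymethoxy)-4-(triisopropylsilyloxy)phenyl}-1-(methoxymethoxy)-2-phenylethyl]-5,6-dihydro-2H-pyran-2-one
Product: 23 (5S,6S)-5-(tert-butyldimethylsilyloxy)-6-[(1R,2S)-2-{3-[(E)-cinnamoyl]-4-hydroxy-2,6-bis(methoxymethoxy)phenyl}-1-(methoxymethoxy)-2-phenylethyl]-5,6-dihydro-2H-pyran-2-one
Conditions: Bu4NF/AcOH (1:1), THF, 0 °C
Reagents that add atoms: none
Why: Fluoride cleaves the aryl silyl ether (phenoxide leaving group, activated by the ortho carbonyl) much faster than the hindered secondary TBS ether, and the acetic acid buffer keeps the liberated phenol protonated so that no uncatalysed cyclisation sets in (fluoride desilylation).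

Step 14
Reactants: 23 (5S,6S)-5-(tert-butyldimethylsilyloxy)-6-[(1R,2S)-2-{3-[(E)-cinnamoyl]-4-hydroxy-2,6-bis(methoxymethoxy)phenyl}-1-(methoxymethoxy)-2-phenylethyl]-5,6-dihydro-2H-pyran-2-one
Product: 24 (S)-6-{(1S,2R)-2-[(2S,3S)-3-(tert-butyldimethylsilyloxy)-6-oxo-3,6-dihydro-2H-pyran-2-yl]-2-(methoxymethoxy)-1-phenylethyl}-5,7-bis(methoxymethoxy)-2-phenylchroman-4-one
Conditions: quinidine-derived bifunctional thiourea 1-[3,5-bis(trifluoromethyl)phenyl]-3-[(8R,9R)-6'-methoxycinchonan-9-yl]thiourea (15 mol%), toluene, −10 °C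
Reagents that add atoms: none
Why: The quinuclidine nitrogen of the catalyst deprotonates or hydrogen-bonds the single free phenol (O1–H) while the thiourea binds the chalcone carbonyl, and the phenoxide adds to the β-carbon of the s-cis enone in an intramolecular oxa-Michael reaction, after which the enol is protonated at C3. The closest known reaction type is the cinchona-thiourea-catalysed asymmetric cyclisation of 2'-hydroxychalcone-type enones to flavanones, the small-molecule counterpart of the chalcone isomerase step of flavonoid biosynthesis; that precedent is strongest for ester-activated enones, so stereoinduction on this unactivated chalcone is the main uncertainty. Ring C is closed in the 6-endo-trig mode by forming the O1–C2 bond. The new stereocentre C2 is set by the catalyst, which shields one face of the enone, while the remote side-chain stereocentres give no useful bias, so the C2 epimers are diastereomers and separable. The step needs O-regioselectivity (closure through O1, not O5) and facial selectivity at C2; the first is secured in the substrate because the two oxygens flanking the side chain are MOM ethers and only the oxygen para to it is free, the second by the catalyst. The MOM ether at L7 and the TBS ether at L5 keep the side-chain oxygens from adding to the unsaturated lactone or translactonising under the mildly basic conditions.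

Step 15
Reactants: 24 (S)-6-{(1S,2R)-2-[(2S,3S)-3-(tert-butyldimethylsilyloxy)-6-oxo-3,6-dihydro-2H-pyran-2-yl]-2-(methoxymethoxy)-1-phenylethyl}-5,7-bis(methoxymethoxy)-2-phenylchroman-4-one
Product: 25 (S)-5,7-dihydroxy-6-{(1S,2R)-2-hydroxy-2-[(2R,3S)-3-hydroxy-6-oxo-3,6-dihydro-2H-pyran-2-yl]-1-phenylethyl}-2-phenylchroman-4-one (CNP0136207.1)
Conditions: 3 M aq. HCl/THF (1:2), 40 °C
Reagents that add atoms: none
Why: Aqueous acid hydrolyses the three methoxymethyl acetals and the silyl ether (acetal hydrolysis and protodesilylation) under conditions in which the flavanone C2 centre and the unsaturated lactone should be stable, whereas base is avoided because it would open ring C and trigger oxa-Michael addition of the L7 hydroxyl to the lactone.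

**Compound list**

1 | phloroglucinol | Oc1cc(O)cc(O)c1 | starting material
2 | 5-(triisopropylsilyloxy)benzene-1,3-diol | Oc1cc(O)cc(O[Si](C(C)C)(C(C)C)C(C)C)c1 | intermediate
3 | [3,5-bis(methoxymethoxy)phenoxy]triisopropylsilane | COCOc1cc(OCOC)cc(O[Si](C(C)C)(C(C)C)C(C)C)c1 | intermediate
4 | (2S,3S)-3-phenylglycidol [(2S,3S)-(3-phenyloxiran-2-yl)methanol] | OC[C@@H]1O[C@H]1c1ccccc1 | starting material
5 | triethyl{[(2S,3S)-3-phenyloxiran-2-yl]methoxy}silane | CC[Si](CC)(CC)OC[C@@H]1O[C@H]1c1ccccc1 | intermediate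
6 | 2,6-bis(methoxymethoxy)-4-(triisopropylsilyloxy)phenyllithium (not isolated) | [Li]c1c(OCOC)cc(O[Si](C(C)C)(C(C)C)C(C)C)cc1OCOC | intermediate
7 | [2,6-bis(methoxymethoxy)-4-(triisopropylsilyloxy)phenyl]magnesium bromide (not isolated) | Br[Mg]c1c(OCOC)cc(O[Si](C(C)C)(C(C)C)C(C)C)cc1OCOC | intermediate
8 | (2R,3S)-3-[2,6-bis(methoxymethoxy)-4-(triisopropylsilyloxy)phenyl]-3-phenyl-1-(triethylsilyloxy)propan-2-ol | CC[Si](CC)(CC)OC[C@H](O)[C@@H](c1ccccc1)c1c(OCOC)cc(O[Si](C(C)C)(C(C)C)C(C)C)cc1OCOC | intermediate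
9 | triethyl{(2R,3S)-3-[2,6-bis(methoxymethoxy)-4-(triisopropylsilyloxy)phenyl]-2-(methoxymethoxy)-3-phenylpropoxy}silane | CC[Si](CC)(CC)OC[C@H](OCOC)[C@@H](c1ccccc1)c1c(OCOC)cc(O[Si](C(C)C)(C(C)C)C(C)C)cc1OCOC | intermediate
10 | {(2R,3S)-3-[3-bromo-2,6-bis(methoxymethoxy)-4-(triisopropylsilyloxy)phenyl]-2-(methoxymethoxy)-3-phenylpropoxy}triethylsilane | CC[Si](CC)(CC)OC[C@H](OCOC)[C@@H](c1ccccc1)c1c(OCOC)cc(O[Si](C(C)C)(C(C)C)C(C)C)c(Br)c1OCOC | intermediate
11 | (E)-N-methoxy-N-methylcinnamamide | CON(C)C(=O)/C=C/c1ccccc1 | starting material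
12 | {2,4-bis(methoxymethoxy)-3-[(1S,2R)-2-(methoxymethoxy)-1-phenyl-3-(triethylsilyloxy)propyl]-6-(triisopropylsilyloxy)phenyl}lithium (not isolated) | CC[Si](CC)(CC)OC[C@H](OCOC)[C@@H](c1ccccc1)c1c(OCOC)cc(O[Si](C(C)C)(C(C)C)C(C)C)c([Li])c1OCOC | intermediate
13 | lithium alkoxide of the N-methoxy-N-methyl hemiaminal formed from 12 and 11 (tetrahedral adduct, both epimers at the new carbon, not isolated) | CC[Si](CC)(CC)OC[C@H](OCOC)[C@@H](c1ccccc1)c1c(OCOC)cc(O[Si](C(C)C)(C(C)C)C(C)C)c(C(O[Li])(/C=C/c2ccccc2)N(C)OC)c1OCOC | intermediate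
14 | (E)-1-{2,4-bis(methoxymethoxy)-3-[(1S,2R)-2-(methoxymethoxy)-1-phenyl-3-(triethylsilyloxy)propyl]-6-(triisopropylsilyloxy)phenyl}-3-phenylprop-2-en-1-one | CC[Si](CC)(CC)OC[C@H](OCOC)[C@@H](c1ccccc1)c1c(OCOC)cc(O[Si](C(C)C)(C(C)C)C(C)C)c(C(=O)/C=C/c2ccccc2)c1OCOC | intermediate
15 | (2R,3S)-3-{3-[(E)-cinnamoyl]-2,6-bis(methoxymethoxy)-4-(triisopropylsilyloxy)phenyl}-2-(methoxymethoxy)-3-phenylpropanal | O=C[C@H](OCOC)[C@@H](c1ccccc1)c1c(OCOC)cc(O[Si](C(C)C)(C(C)C)C(C)C)c(C(=O)/C=C/c2ccccc2)c1OCOC | intermediate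
16 | allyloxy(tert-butyl)dimethylsilane | C=CCO[Si](C)(C)C(C)(C)C | starting material
17 | (Z)-3-(tert-butyldimethylsilyloxy)allyllithium (oxygen-chelated, not isolated) | [Li]C/C=C\O[Si](C)(C)C(C)(C)C | intermediate
18 | (Z)-tert-butyldimethyl{[3-(tributylstannyl)prop-1-en-1-yl]oxy}silane | CCCC[Sn](CCCC)(CCCC)C/C=C\O[Si](C)(C)C(C)(C)C | intermediate
19 | (E)-1-{3-[(1S,2R,3S,4S)-4-(tert-butyldimethylsilyloxy)-3-hydroxy-2-(methoxymethoxy)-1-phenylhex-5-en-1-yl]-2,4-bis(methoxymethoxy)-6-(triisopropylsilyloxy)phenyl}-3-phenylprop-2-en-1-one | C=C[C@H](O[Si](C)(C)C(C)(C)C)[C@@H](O)[C@H](OCOC)[C@@H](c1ccccc1)c1c(OCOC)cc(O[Si](C(C)C)(C(C)C)C(C)C)c(C(=O)/C=C/c2ccccc2)c1OCOC | intermediate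
20 | acryloyl chloride | C=CC(=O)Cl | starting material
21 | (1S,2R,3S,4S)-4-(tert-butyldimethylsilyloxy)-1-{3-[(E)-cinnamoyl]-2,6-bis(methoxymethoxy)-4-(triisopropylsilyloxy)phenyl}-2-(methoxymethoxy)-1-phenylhex-5-en-3-yl acrylate | C=C[C@H](O[Si](C)(C)C(C)(C)C)[C@@H](OC(=O)C=C)[C@H](OCOC)[C@@H](c1ccccc1)c1c(OCOC)cc(O[Si](C(C)C)(C(C)C)C(C)C)c(C(=O)/C=C/c2ccccc2)c1OCOC | intermediate
22 | (5S,6S)-5-(tert-butyldimethylsilyloxy)-6-[(1R,2S)-2-{3-[(E)-cinnamoyl]-2,6-bis(methoxymethoxy)-4-(triisopropylsilyloxy)phenyl}-1-(methoxymethoxy)-2-phenylethyl]-5,6-dihydro-2H-pyran-2-one | O=C1C=C[C@H](O[Si](C)(C)C(C)(C)C)[C@H]([C@H](OCOC)[C@@H](c2ccccc2)c2c(OCOC)cc(O[Si](C(C)C)(C(C)C)C(C)C)c(C(=O)/C=C/c3ccccc3)c2OCOC)O1 | intermediate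
23 | (5S,6S)-5-(tert-butyldimethylsilyloxy)-6-[(1R,2S)-2-{3-[(E)-cinnamoyl]-4-hydroxy-2,6-bis(methoxymethoxy)phenyl}-1-(methoxymethoxy)-2-phenylethyl]-5,6-dihydro-2H-pyran-2-one | O=C1C=C[C@H](O[Si](C)(C)C(C)(C)C)[C@H]([C@H](OCOC)[C@@H](c2ccccc2)c2c(OCOC)cc(O)c(C(=O)/C=C/c3ccccc3)c2OCOC)O1 | intermediate
24 | (S)-6-{(1S,2R)-2-[(2S,3S)-3-(tert-butyldimethylsilyloxy)-6-oxo-3,6-dihydro-2H-pyran-2-yl]-2-(methoxymethoxy)-1-phenylethyl}-5,7-bis(methoxymethoxy)-2-phenylchroman-4-one | O=C1C=C[C@H](O[Si](C)(C)C(C)(C)C)[C@H]([C@H](OCOC)[C@@H](c2ccccc2)c2c(OCOC)cc3c(c2OCOC)C(=O)C[C@@H](c2ccccc2)O3)O1 | intermediate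
25 | (S)-5,7-dihydroxy-6-{(1S,2R)-2-hydroxy-2-[(2R,3S)-3-hydroxy-6-oxo-3,6-dihydro-2H-pyran-2-yl]-1-phenylethyl}-2-phenylchroman-4-one (CNP0136207.1) | O=C1C=C[C@H](O)[C@H]([C@H](O)[C@@H](c2ccccc2)c2c(O)cc3c(c2O)C(=O)C[C@@H](c2ccccc2)O3)O1 | target

**Step count and risks**

Total step count: 15.

Longest linear sequence: 13 steps (1 → 2 → 3 → 8 → 9 → 10 → 14 → 15 → 19 → 21 → 22 → 23 → 24 → 25). Steps 3 and 9 are short side branches.

Steps most likely to fail:

- **Step 14 (key step).** Insufficient facial discrimination by the catalyst on an unactivated, doubly ortho-substituted chalcone, or slow turnover that lets reversible ring opening erode selectivity. Fallback: starting from 23, the cyclisation is run without a chiral catalyst (i-Pr2NEt, MeCN, 40 °C; classical base-mediated chalcone–flavanone isomerisation). This should give both C2 epimers, 24 and the (2R)-configured flavanone epimer F1, which are diastereomers and can be separated by chromatography. F1 is resubjected to the same conditions (retro-oxa-Michael to 23 and re-closure), so that material is funnelled to 24, where the route is rejoined.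

- **Step 7.** Sluggish addition of the hindered aryllithium (flanked by OTIPS and OMOM) to the Weinreb amide, with O-to-C silyl migration or protonation taking over on warming. Fallback: starting from 10, the same exchange gives 12, which is trapped at −78 °C with the smaller and more electrophilic (E)-cinnamaldehyde to give the diaryl-substituted allylic alcohol F2 (both carbinol epimers). Oxidation of F2 with MnO2 (CH2Cl2, rt) gives the enone and rejoins the route at 14.

- **Step 4.** Slow opening of the benzylic epoxide carbon by the doubly ortho-substituted aryl nucleophile, with Lewis-acid-induced epoxide rearrangement or bromohydrin formation by the magnesium salts competing. Fallback: starting from 3 and 5, the bond is made by Friedel–Crafts alkylation instead. The arene attacks the hydrogen-bond-activated epoxide in hexafluoroisopropanol (0 °C to rt) at the benzylic carbon with inversion, at the ring position para to OTIPS (the least hindered activated site). This leads directly to 8 without any new intermediate (no new compound, F0).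

Further compounds
F1 | step 14 | (R)-6-{(1S,2R)-2-[(2S,3S)-3-(tert-butyldimethylsilyloxy)-6-oxo-3,6-dihydro-2H-pyran-2-yl]-2-(methoxymethoxy)-1-phenylethyl}-5,7-bis(methoxymethoxy)-2-phenylchroman-4-one (C2 epimer of 24) | O=C1C=C[C@H](O[Si](C)(C)C(C)(C)C)[C@H]([C@H](OCOC)[C@@H](c2ccccc2)c2c(OCOC)cc3c(c2OCOC)C(=O)C[C@H](c2ccccc2)O3)O1
F2 | step 7 | (E)-1-{2,4-bis(methoxymethoxy)-3-[(1S,2R)-2-(methoxymethoxy)-1-phenyl-3-(triethylsilyloxy)propyl]-6-(triisopropylsilyloxy)phenyl}-3-phenylprop-2-en-1-ol (both carbinol epimers) | CC[Si](CC)(CC)OC[C@H](OCOC)[C@@H](c1ccccc1)c1c(OCOC)cc(O[Si](C(C)C)(C(C)C)C(C)C)c(C(O)/C=C/c2ccccc2)c1OCOC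
F0 | step 4 | none | none
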